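**Retrosynthetic overview**
- The oxane O–C2 bond is cut last: a biomimetic oxidative cyclisation through a p-quinone methide leads back to C2-symmetric (3S,5S)-1,7-bis(4-hydroxy-3-methoxyphenyl)heptane-3,5-diol, whose two benzylic CH2 groups are equivalent through the C2 axis.
- The diol, as its bis-benzyl ether, is cut two-directionally at C1–C2 and C6–C7: two equivalents of a 4-(benzyloxy)-3-methoxybenzyl Grignard reagent plus one (2R,4R)-1,2:4,5-diepoxypentane.
- Both oxirane rings of the bis-epoxide are closed in one operation from (2R,4R)-1,5-dichloropentane-2,4-diol and opened in the same flask. The dichlorodiol comes from Noyori hydrogenation of 1,5-dichloropentane-2,4-dione, which sets both carbinol centres.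
- Ring order: the two oxiranes together first (transient), the oxane last; both arene rings are bought.

Assumption: both chlorine-containing starting materials are catalogue chemicals; the diarylheptanoid chain is numbered C1 to C7 starting from the carbon that becomes the aryl-bearing oxane carbon.

**Step 1**
Reactants: 1 1,5-dichloropentane-2,4-dione
Product: 2 (2R,4R)-1,5-dichloropentane-2,4-diol
Conditions: H2 (80 atm), RuCl2[(S)-BINAP] (0.2 mol%), MeOH, 75 °C; recrystallise
Reagents that add atoms: none
Why: Noyori asymmetric hydrogenation of a 1,3-diketone, in which RuCl2[(S)-BINAP] reduces the chelated β-dicarbonyl twice with the same facial sense, so the anti, C2-symmetric (2R,4R) diol forms in high ee, the minor meso diol is lost on recrystallisation and the C–Cl bonds survive.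

**Step 2**
Reactants: 2 (2R,4R)-1,5-dichloropentane-2,4-diol; 3 4-(benzyloxy)-3-methoxybenzyl chloride
Product: 6 (3S,5S)-1,7-bis[4-(benzyloxy)-3-methoxyphenyl]heptane-3,5-diol, via bis-epoxide 4 (not isolated), via Grignard reagent 5 (not isolated)
Conditions: NaH (2.1 equiv), THF, 0 °C to rt; separately 3 (3.2 equiv), Mg, THF, 0 °C; combine, CuI (10 mol%), −40 to 0 °C; then 1 M HCl
Reagents that add atoms: a second equivalent of 3, 4-(benzyloxy)-3-methoxybenzyl chloride (COc1cc(CCl)ccc1OCc1ccccc1), because 6 holds two of its benzyl units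
Why: Two-fold Williamson-type ring closure (3-exo-tet) of the bis-alkoxide gives the C2-symmetric bis-epoxide, both oxirane rings forming in the same operation without touching the C–O bonds of the stereocentres, and two equivalents of the copper-catalysed Grignard reagent then open the two oxiranes by SN2 attack at their unhindered CH2 termini (two-directional epoxide opening), so both carbinol centres carry over unchanged and the descriptors change from R to S only because the CIP priorities change.

**Step 3**
Reactants: 6 (3S,5S)-1,7-bis[4-(benzyloxy)-3-methoxyphenyl]heptane-3,5-diol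
Product: 7 (3S,5S)-1,7-bis(4-hydroxy-3-methoxyphenyl)heptane-3,5-diol
Conditions: H2 (1 atm), Pd/C (10 wt%), EtOAc–MeOH, rt
Reagents that add atoms: none
Why: Catalytic hydrogenolysis of the two aryl benzyl ethers frees both phenols, the molecule has no other reducible or benzylic C–O group, and the stereocentres are untouched.

**Step 4**
Reactants: 7 (3S,5S)-1,7-bis(4-hydroxy-3-methoxyphenyl)heptane-3,5-diol
Product: 9 (2S,4R,6S)-2-(4-hydroxy-3-methoxyphenyl)-6-[2-(4-hydroxy-3-methoxyphenyl)ethyl]oxan-4-ol, via p-quinone methide 8 (not isolated)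
Conditions: DDQ (0.9 equiv), MeCN–CH2Cl2, 4 Å MS, 0 °C to rt; then PPTS (10 mol%), rt; recover unreacted 7
Reagents that add atoms: none
Why: Biomimetic oxidative cycloetherification, in which DDQ dehydrogenates one 4-alkylphenol unit (the two are equivalent through the C2 axis) to the p-quinone methide, the C5 hydroxyl adds to its exocyclic carbon (intramolecular oxa-1,6-conjugate addition with rearomatisation through a six-membered chair with the aryl group equatorial), and because this closure is reversible under acid the new centre settles as the all-equatorial 2,4,6-cis oxane, which is 2S.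

**Compound list**
1 | 1,5-dichloropentane-2,4-dione | ClCC(=O)CC(=O)CCl | starting material
2 | (2R,4R)-1,5-dichloropentane-2,4-diol | ClC[C@H](O)C[C@@H](O)CCl | intermediate
3 | 4-(benzyloxy)-3-methoxybenzyl chloride, i.e. 1-(benzyloxy)-4-(chloromethyl)-2-methoxybenzene | COc1cc(CCl)ccc1OCc1ccccc1 | starting material
4 | (2R,4R)-1,2:4,5-diepoxypentane, i.e. (2R,2'R)-2,2'-methylenebis(oxirane) | C1O[C@@H]1C[C@@H]2CO2 | intermediate
5 | [4-(benzyloxy)-3-methoxybenzyl]magnesium chloride | COc1cc(C[Mg]Cl)ccc1OCc1ccccc1 | intermediate
6 | (3S,5S)-1,7-bis[4-(benzyloxy)-3-methoxyphenyl]heptane-3,5-diol | COc1cc(CC[C@H](O)C[C@@H](O)CCc2ccc(OCc3ccccc3)c(OC)c2)ccc1OCc1ccccc1 | intermediate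
7 | (3S,5S)-1,7-bis(4-hydroxy-3-methoxyphenyl)heptane-3,5-diol, (3S,5S)-octahydrocurcumin | COc1cc(CC[C@H](O)C[C@@H](O)CCc2ccc(O)c(OC)c2)ccc1O | intermediate
8 | 4-[(3S,5S)-3,5-dihydroxy-7-(4-hydroxy-3-methoxyphenyl)heptylidene]-2-methoxycyclohexa-2,5-dien-1-one | COc1cc(CC[C@H](O)C[C@@H](O)CC=C2C=CC(=O)C(OC)=C2)ccc1O | intermediate
9 | (2S,4R,6S)-2-(4-hydroxy-3-methoxyphenyl)-6-[2-(4-hydroxy-3-methoxyphenyl)ethyl]oxan-4-ol, all three ring substituents cis and equatorial | COc1cc(CC[C@H]2C[C@@H](O)C[C@@H](c3ccc(O)c(OC)c3)O2)ccc1O | target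

**Totals**
Total step count: 4. Longest linear sequence: 4 (1 → 2 → 6 → 7 → 9); the Grignard reagent 5 is made from bought 3 inside step 2, and two equivalents of it are built into 6.

**Steps most likely to fail, with fallbacks**

Step 4 is the riskiest. The product still carries a second 4-alkylphenol unit and a benzylic ether, so over-oxidation and quinone methide tautomerisation compete, and the yield per pass is capped near 50% with recovery of 7. The fallback sets out from 6 and comes back at 9. It closes the ring before the phenols are freed: DDQ (0.9 equiv), CH2Cl2, 4 Å MS, 0 °C oxidises one 3,4-dialkoxyarene unit of 6 to a benzylic cation (no quinone methide, no free phenol exposed to the oxidant), which the C5 hydroxyl traps to give (2S,4R,6S)-2-[4-(benzyloxy)-3-methoxyphenyl]-6-{2-[4-(benzyloxy)-3-methoxyphenyl]ethyl}oxan-4-ol F1. Short hydrogenolysis (H2 1 atm, Pd/C, EtOAc, rt) then removes both aryl benzyl groups, which cleave much faster than the cyclic benzylic C2–O bond, and gives 9.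

Step 2 is next. Wurtz homocoupling while 5 is made, chlorohydrin formation by magnesium chloride and incomplete second opening can all lower the yield. The fallback sets out from 3 and comes back at 6, replacing the Grignard reagent by a stabilised carbanion. PhSO2Na, DMF, 60 °C converts 3 into 1-(benzyloxy)-2-methoxy-4-[(phenylsulfonyl)methyl]benzene F2. Its lithio derivative (n-BuLi, THF, −78 °C, 2.4 equiv) opens both oxiranes of 4 (made from 2 with NaH as before; BF3·OEt2, −78 °C) to (3R,5R)-1,7-bis[4-(benzyloxy)-3-methoxyphenyl]-1,7-bis(phenylsulfonyl)heptane-3,5-diol F3, a mixture of epimers at C1 and C7 with the same carbinol geometry as 6. Reductive desulfonylation (Mg, MeOH, rt) then gives 6.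

Step 1 is third. High-pressure hydrogenation of a bis(α-chloro ketone) can suffer catalyst deactivation, some C–Cl loss and meso diol. The fallback sets out from 1 and comes back at 4, replacing asymmetric reduction by resolution. NaBH4, MeOH, 0 °C gives 1,5-dichloropentane-2,4-diol F4 as a mixture of stereoisomers, and KOH, Et2O closes it to 1,2:4,5-diepoxypentane F5 as a mixture of stereoisomers. Hydrolytic kinetic resolution follows, using the enantiomer of the (salen)CoOAc catalyst (trivalent cobalt) that hydrolyses S-configured oxirane carbons, with H2O (1.0 equiv), 0 °C to rt. This converts the unwanted isomers into (2S,4S)-pentane-1,2,4,5-tetraol F6 and (2S)-3-[(2R)-oxiran-2-yl]propane-1,2-diol F7, and leaves 4 (at most 25%), which is distilled off and opened with 5 as in step 2.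

**Further compounds**
F1 | step 4 | (2S,4R,6S)-2-[4-(benzyloxy)-3-methoxyphenyl]-6-{2-[4-(benzyloxy)-3-methoxyphenyl]ethyl}oxan-4-ol | COc1cc(CC[C@H]2C[C@@H](O)C[C@@H](c3ccc(OCc4ccccc4)c(OC)c3)O2)ccc1OCc1ccccc1
F2 | step 2 | 1-(benzyloxy)-2-methoxy-4-[(phenylsulfonyl)methyl]benzene | COc1cc(CS(=O)(=O)c2ccccc2)ccc1OCc1ccccc1
F3 | step 2 | (3R,5R)-1,7-bis[4-(benzyloxy)-3-methoxyphenyl]-1,7-bis(phenylsulfonyl)heptane-3,5-diol, epimers at C1 and C7 | COc1cc(C(C[C@H](O)C[C@@H](O)CC(c2ccc(OCc3ccccc3)c(OC)c2)S(=O)(=O)c2ccccc2)S(=O)(=O)c2ccccc2)ccc1OCc1ccccc1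
F4 | step 1 | 1,5-dichloropentane-2,4-diol, mixture of stereoisomers | ClCC(O)CC(O)CCl
F5 | step 1 | 1,2:4,5-diepoxypentane, mixture of stereoisomers | C1OC1CC1CO1
F6 | step 1 | (2S,4S)-pentane-1,2,4,5-tetraol | OC[C@@H](O)C[C@H](O)CO
F7 | step 1 | (2S)-3-[(2R)-oxiran-2-yl]propane-1,2-diol | OC[C@@H](O)C[C@@H]1CO1
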